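**Plan**
Flavone 1 is the unit joined through C8. Flavone 2 is the unit joined through C2' of its ring B.
Cuts, in retrosynthetic order: the four O–benzyl bonds; O1–C2 and C2–C3 of flavone 2 (cyclodehydration, Claisen condensation); C2'–C3' and C1'–C6' of ring B of flavone 2 ([4+2]); the C8–alkyne bond; O1–C2 and C2–C3 of flavone 1.
Enabling feature: ring B of flavone 2 carries its oxygen on C4', para to C1' (which bears the pyranone, a masked ester carbon) and meta to C2' (bonded to C8 of flavone 1). A 1-methoxy-3-silyloxybutadiene leaves exactly this pattern on a 3-arylpropiolate.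
Forward order: ring C of flavone 1 closes first (chalcone, oxidative cyclisation), the alkynoate is attached at C8, ring B of flavone 2 is grown by cycloaddition and aromatisation, and ring C of flavone 2 closes last onto a second portion of acetophenone 2.
Stereochemistry: the target has no stereocentre; the E-alkene of 5 and the CH(OMe) centre of 10 are transient.

Key step: step 6

Assumption: the target SMILES carries no axial descriptor, so the C8–C2' biaryl axis (three ortho substituents) is left uncontrolled and every biaryl from 11 onward is taken as the racemate.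

Step 1
Reactants: 1 2',4',6'-trihydroxyacetophenone
Product: 2 1-[2,4-bis(benzyloxy)-6-hydroxyphenyl]ethanone
Conditions: BnBr (2.1 equiv), K2CO3 (2.2 equiv), DMF, rt → 50 °C
Reagents that add atoms: benzyl bromide, BrCc1ccccc1
Why: Williamson ether synthesis: the 4-OH and one ortho OH are alkylated, whereas the remaining ortho OH is held in a hydrogen bond to the acetyl oxygen and resists the mild base, so the phenol that later closes each pyranone stays free.

Step 2
Reactants: 2 1-[2,4-bis(benzyloxy)-6-hydroxyphenyl]ethanone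
Product: 3 1-[4,6-bis(benzyloxy)-2-hydroxy-3-iodophenyl]ethanone
Conditions: NIS (1.05 equiv), TFA (cat.), MeCN, 0 °C → rt
Reagents that add atoms: N-iodosuccinimide, O=C1CCC(=O)N1I
Why: Electrophilic aromatic iodination: C3 lies ortho to the free chelated hydroxyl and next to only one benzyloxy group, while C5 is wedged between two, so one equivalent of the iodonium source should substitute C3 alone.

Step 3
Reactants: 3 1-[4,6-bis(benzyloxy)-2-hydroxy-3-iodophenyl]ethanone; 4 4-methoxybenzaldehyde
Product: 5 (E)-1-[4,6-bis(benzyloxy)-2-hydroxy-3-iodophenyl]-3-(4-methoxyphenyl)prop-2-en-1-one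
Conditions: KOH (50% aq.), EtOH–THF, rt
Reagents that add atoms: none
Why: Claisen–Schmidt condensation: the methyl ketone enolate adds to the non-enolisable aldehyde and E1cB loss of water gives the conjugated alkene in its more stable E form, with the aryl iodide and benzyl ethers inert to hydroxide at room temperature.

Step 4
Reactants: 5 (E)-1-[4,6-bis(benzyloxy)-2-hydroxy-3-iodophenyl]-3-(4-methoxyphenyl)prop-2-en-1-one
Product: 6 5,7-bis(benzyloxy)-8-iodo-2-(4-methoxyphenyl)chromen-4-one
Conditions: I2 (0.1 equiv), DMSO, 130 °C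
Reagents that add atoms: none
Why: Iodine-catalysed oxidative cyclisation of a 2'-hydroxychalcone: oxa-Michael closure through the only free phenol and dehydrogenation with DMSO as terminal oxidant form ring C of flavone 1, and since that phenol sits next to the iodine the halogen is forced to C8.

Step 5
Reactants: 6 5,7-bis(benzyloxy)-8-iodo-2-(4-methoxyphenyl)chromen-4-one; 7 methyl prop-2-ynoate
Product: 8 methyl 3-[5,7-bis(benzyloxy)-2-(4-methoxyphenyl)-4-oxochromen-8-yl]prop-2-ynoate
Conditions: PdCl2(PPh3)2 (5 mol%), CuI (10 mol%), K2CO3 (2 equiv), 7 (4 equiv, slow addition), THF, 65 °C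
Reagents that add atoms: none
Why: Sonogashira coupling: oxidative addition of the C8–I bond to zerovalent palladium and transfer of the copper acetylide of 7 are known for propiolate esters when a carbonate replaces the amine base (no aza-Michael loss of 7), and the linear alkyne fits between O1 and the 7-benzyloxy group.

Step 6
Reactants: 8 methyl 3-[5,7-bis(benzyloxy)-2-(4-methoxyphenyl)-4-oxochromen-8-yl]prop-2-ynoate; 9 (E)-1-methoxy-3-(trimethylsilyloxy)buta-1,3-diene
Product: 12 methyl 2-[5,7-bis(benzyloxy)-2-(4-methoxyphenyl)-4-oxochromen-8-yl]-4-hydroxybenzoate, via cyclohexa-1,4-diene cycloadduct 10 (not isolated), via aryl trimethylsilyl ether 11 (not isolated)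
Conditions: 9 (5 equiv, in portions), BHT (cat.), o-xylene, sealed tube, 150 °C; then 1 M HCl, THF, rt
Reagents that add atoms: none
Why: A concerted but strongly asynchronous [4+2] cycloaddition is expected, in which the nucleophilic CH2 terminus of 9 bonds to the alkyne carbon on C8 (beta to the ester, forming C2'–C3') slightly ahead of the union of the methoxy-bearing terminus with the alpha carbon (C1'–C6'). The closest known reaction type is the Diels–Alder benzannulation of 1-alkoxy-3-silyloxybutadienes with 3-arylpropiolates, which delivers 2-aryl-4-hydroxybenzoates. The single new ring, ring B of flavone 2, closes intermolecularly as a six-membered carbocycle from the four diene carbons and the two alkyne carbons, giving cyclohexa-1,4-diene 10, which becomes aromatic by 1,4-loss of methanol (11) and is desilylated by the acid to 12. The one sp3 stereocentre of 10, the CH(OMe) carbon, is erased on aromatisation, so no configuration has to be controlled. Regioselectivity is needed and rests on the ester, which makes the aryl-bearing alkyne carbon the electrophilic terminus and so places the oxygen para to C1' and meta to C2'. Chemoselectivity over C2=C3 of the chromone is secured because that bond is trisubstituted, aryl-conjugated and part of a vinylogous ester, while excess diene, the sealed tube and the inhibitor offset the deactivating, bulky trioxygenated aryl group on the alkyne.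

Step 7
Reactants: 12 methyl 2-[5,7-bis(benzyloxy)-2-(4-methoxyphenyl)-4-oxochromen-8-yl]-4-hydroxybenzoate
Product: 13 methyl 2-[5,7-bis(benzyloxy)-2-(4-methoxyphenyl)-4-oxochromen-8-yl]-4-methoxybenzoate
Conditions: MeI (1.5 equiv), K2CO3 (1.5 equiv), DMF, rt
Reagents that add atoms: iodomethane, CI
Why: Williamson methylation: the C4' phenol created in step 6 is the only hydroxyl in 12, so it alone is alkylated, while the 7-O-benzyl group keeps the neighbouring ester from lactonising onto O7.

Step 8
Reactants: 13 methyl 2-[5,7-bis(benzyloxy)-2-(4-methoxyphenyl)-4-oxochromen-8-yl]-4-methoxybenzoate; 2 1-[2,4-bis(benzyloxy)-6-hydroxyphenyl]ethanone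
Product: 15 1-[2,4-bis(benzyloxy)-6-hydroxyphenyl]-3-{2-[5,7-bis(benzyloxy)-2-(4-methoxyphenyl)-4-oxochromen-8-yl]-4-methoxyphenyl}propane-1,3-dione, via dilithio acetophenone dianion 14 (not isolated)
Conditions: 2 (2.5 equiv), LiN(SiMe3)2 (5.2 equiv), THF, −78 → −10 °C; then 13, −78 °C → rt; 1 M HCl quench
Reagents that add atoms: none
Why: Crossed Claisen condensation of an o-hydroxyacetophenone dianion with a non-enolisable methyl benzoate, the established ester route to flavone 1,3-diketones: carbon acylation at the enolate terminus forms C2–C3 of flavone 2, deprotonation of the product by surplus 14 drives the equilibrium, and pre-forming 14 leaves no free amide base to attack the chromone of 13.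

Step 9
Reactants: 15 1-[2,4-bis(benzyloxy)-6-hydroxyphenyl]-3-{2-[5,7-bis(benzyloxy)-2-(4-methoxyphenyl)-4-oxochromen-8-yl]-4-methoxyphenyl}propane-1,3-dione
Product: 16 5,7-bis(benzyloxy)-8-{2-[5,7-bis(benzyloxy)-4-oxochromen-2-yl]-5-methoxyphenyl}-2-(4-methoxyphenyl)chromen-4-one
Conditions: p-TsOH·H2O (20 mol%), toluene, 90 °C
Reagents that add atoms: none
Why: Acid-catalysed cyclodehydration of an o-hydroxyaryl 1,3-diketone: the free phenol adds to the carbonyl next to ring B (six-membered O1–C2 closure) and loss of water gives the delocalised pyranone under conditions mild enough for benzyl and methyl ethers.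

Step 10
Reactants: 16 5,7-bis(benzyloxy)-8-{2-[5,7-bis(benzyloxy)-4-oxochromen-2-yl]-5-methoxyphenyl}-2-(4-methoxyphenyl)chromen-4-one
Product: 17 8-[2-(5,7-dihydroxy-4-oxochromen-2-yl)-5-methoxyphenyl]-5,7-dihydroxy-2-(4-methoxyphenyl)chromen-4-one (CNP0394081.0)
Conditions: H2 (1 atm), Pd/C (10 wt%), THF–MeOH, rt
Reagents that add atoms: none
Why: Catalytic hydrogenolysis: the four benzylic C–O bonds are cleaved on palladium, whereas the two aryl methyl ethers are inert and the C2=C3 bonds of both chromones, being part of delocalised pyranones, are not reduced at atmospheric pressure.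

**Compound list**
1 | 2',4',6'-trihydroxyacetophenone | CC(=O)c1c(O)cc(O)cc1O | starting material
2 | 1-[2,4-bis(benzyloxy)-6-hydroxyphenyl]ethanone | CC(=O)c1c(O)cc(OCc2ccccc2)cc1OCc1ccccc1 | intermediate
3 | 1-[4,6-bis(benzyloxy)-2-hydroxy-3-iodophenyl]ethanone | CC(=O)c1c(O)c(I)c(OCc2ccccc2)cc1OCc1ccccc1 | intermediate
4 | 4-methoxybenzaldehyde | COc1ccc(C=O)cc1 | starting material
5 | (E)-1-[4,6-bis(benzyloxy)-2-hydroxy-3-iodophenyl]-3-(4-methoxyphenyl)prop-2-en-1-one | COc1ccc(/C=C/C(=O)c2c(O)c(I)c(OCc3ccccc3)cc2OCc2ccccc2)cc1 | intermediate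
6 | 5,7-bis(benzyloxy)-8-iodo-2-(4-methoxyphenyl)chromen-4-one | COc1ccc(-c2cc(=O)c3c(OCc4ccccc4)cc(OCc4ccccc4)c(I)c3o2)cc1 | intermediate
7 | methyl prop-2-ynoate (methyl propiolate) | C#CC(=O)OC | starting material
8 | methyl 3-[5,7-bis(benzyloxy)-2-(4-methoxyphenyl)-4-oxochromen-8-yl]prop-2-ynoate | COC(=O)C#Cc1c(OCc2ccccc2)cc(OCc2ccccc2)c2c(=O)cc(-c3ccc(OC)cc3)oc12 | intermediate
9 | (E)-1-methoxy-3-(trimethylsilyloxy)buta-1,3-diene | CO/C=C/C(=C)O[Si](C)(C)C | starting material
10 | methyl 2-[5,7-bis(benzyloxy)-2-(4-methoxyphenyl)-4-oxochromen-8-yl]-6-methoxy-4-(trimethylsilyloxy)cyclohexa-1,4-diene-1-carboxylate (racemic, not isolated) | COC(=O)C1=C(CC(O[Si](C)(C)C)=CC1OC)c1c(OCc2ccccc2)cc(OCc2ccccc2)c2c(=O)cc(-c3ccc(OC)cc3)oc12 | intermediate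
11 | methyl 2-[5,7-bis(benzyloxy)-2-(4-methoxyphenyl)-4-oxochromen-8-yl]-4-(trimethylsilyloxy)benzoate (not isolated) | COC(=O)c1ccc(O[Si](C)(C)C)cc1-c1c(OCc2ccccc2)cc(OCc2ccccc2)c2c(=O)cc(-c3ccc(OC)cc3)oc12 | intermediate
12 | methyl 2-[5,7-bis(benzyloxy)-2-(4-methoxyphenyl)-4-oxochromen-8-yl]-4-hydroxybenzoate | COC(=O)c1ccc(O)cc1-c1c(OCc2ccccc2)cc(OCc2ccccc2)c2c(=O)cc(-c3ccc(OC)cc3)oc12 | intermediate
13 | methyl 2-[5,7-bis(benzyloxy)-2-(4-methoxyphenyl)-4-oxochromen-8-yl]-4-methoxybenzoate | COC(=O)c1ccc(OC)cc1-c1c(OCc2ccccc2)cc(OCc2ccccc2)c2c(=O)cc(-c3ccc(OC)cc3)oc12 | intermediate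
14 | dilithium 3,5-bis(benzyloxy)-2-(1-oxidoethenyl)phenolate (dianion of 2, not isolated) | [Li+].[Li+].C=C([O-])c1c([O-])cc(OCc2ccccc2)cc1OCc1ccccc1 | intermediate
15 | 1-[2,4-bis(benzyloxy)-6-hydroxyphenyl]-3-{2-[5,7-bis(benzyloxy)-2-(4-methoxyphenyl)-4-oxochromen-8-yl]-4-methoxyphenyl}propane-1,3-dione (drawn as the diketo tautomer) | COc1ccc(C(=O)CC(=O)c2c(O)cc(OCc3ccccc3)cc2OCc2ccccc2)c(-c2c(OCc3ccccc3)cc(OCc3ccccc3)c3c(=O)cc(-c4ccc(OC)cc4)oc23)c1 | intermediate
16 | 5,7-bis(benzyloxy)-8-{2-[5,7-bis(benzyloxy)-4-oxochromen-2-yl]-5-methoxyphenyl}-2-(4-methoxyphenyl)chromen-4-one | COc1ccc(-c2cc(=O)c3c(OCc4ccccc4)cc(OCc4ccccc4)c(-c4cc(OC)ccc4-c4cc(=O)c5c(OCc6ccccc6)cc(OCc6ccccc6)cc5o4)c3o2)cc1 | intermediate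
17 | 8-[2-(5,7-dihydroxy-4-oxochromen-2-yl)-5-methoxyphenyl]-5,7-dihydroxy-2-(4-methoxyphenyl)chromen-4-one (CNP0394081.0) | COc1ccc(-c2cc(=O)c3c(O)cc(O)c(-c4cc(OC)ccc4-c4cc(=O)c5c(O)cc(O)cc5o4)c3o2)cc1 | target

**Step count**
Total steps: 10.
Longest linear sequence: 10 (1 → 2 → 3 → 5 → 6 → 8 → 12 → 13 → 15 → 16 → 17). Compound 2 re-enters in step 8 without extra steps.

**Steps most likely to fail**

Step 6. The trioxygenated ring A feeds electron density into the alkyne, and its two ortho substituents crowd the beta carbon. The cycloaddition may therefore be slower than thermal decay of the diene, and conversion may stall. The fallback gives up ring construction and forms the C8–C2' bond by Suzuki–Miyaura coupling. It sets out from 6. Commercial methyl 2-bromo-4-methoxybenzoate is borylated (bis(pinacolato)diboron, PdCl2(dppf), KOAc, dioxane, 90 °C) to methyl 4-methoxy-2-(4,4,5,5-tetramethyl-1,3,2-dioxaborolan-2-yl)benzoate F1. This is coupled with 6 (Pd(OAc)2, SPhos, K3PO4, toluene–water, 100 °C), and the sequence comes back to the route at 13.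

Step 8. The ester carbonyl of 13 is shielded by the perpendicular flavonyl group and deactivated by the para methoxy group. Intermolecular C-acylation may therefore lose out to proton exchange, self-condensation of the acetophenone or conjugate attack at C2 of the chromone. The fallback makes the acyl transfer intramolecular (Baker–Venkataraman rearrangement). It sets out from 13. Saponification (LiOH, THF–MeOH–water, 50 °C) gives 2-[5,7-bis(benzyloxy)-2-(4-methoxyphenyl)-4-oxochromen-8-yl]-4-methoxybenzoic acid F2. Steglich esterification with phenol 2 (EDC·HCl, DMAP, CH2Cl2, rt) gives 2-acetyl-3,5-bis(benzyloxy)phenyl 2-[5,7-bis(benzyloxy)-2-(4-methoxyphenyl)-4-oxochromen-8-yl]-4-methoxybenzoate F3. Base (KOH, pyridine, 50 °C) then moves the aroyl group from oxygen to the acetyl carbon, and the sequence comes back to the route at 15.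

Step 5. Base-induced oligomerisation and oxidative homocoupling of 7 may consume the alkyne faster than the hindered, electron-rich iodide undergoes oxidative addition. The fallback installs a robust ethynyl group first and adds the ester carbon afterwards. It sets out from 6. Sonogashira coupling with trimethylsilylacetylene (PdCl2(PPh3)2, CuI, Et3N–DMF, 60 °C) gives 5,7-bis(benzyloxy)-2-(4-methoxyphenyl)-8-[(trimethylsilyl)ethynyl]chromen-4-one F4. Desilylation (K2CO3, MeOH–THF, rt) gives 5,7-bis(benzyloxy)-8-ethynyl-2-(4-methoxyphenyl)chromen-4-one F5. Oxidative methoxycarbonylation (PdCl2 cat., CuCl2, NaOAc, CO 1 atm, MeOH–THF, rt) brings the sequence back to the route at 8.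

**Further compounds**
F1 | step 6 | methyl 4-methoxy-2-(4,4,5,5-tetramethyl-1,3,2-dioxaborolan-2-yl)benzoate | COC(=O)c1ccc(OC)cc1B1OC(C)(C)C(C)(C)O1
F2 | step 8 | 2-[5,7-bis(benzyloxy)-2-(4-methoxyphenyl)-4-oxochromen-8-yl]-4-methoxybenzoic acid | COc1ccc(C(=O)O)c(-c2c(OCc3ccccc3)cc(OCc3ccccc3)c3c(=O)cc(-c4ccc(OC)cc4)oc23)c1
F3 | step 8 | 2-acetyl-3,5-bis(benzyloxy)phenyl 2-[5,7-bis(benzyloxy)-2-(4-methoxyphenyl)-4-oxochromen-8-yl]-4-methoxybenzoate | COc1ccc(C(=O)Oc2cc(OCc3ccccc3)cc(OCc3ccccc3)c2C(C)=O)c(-c2c(OCc3ccccc3)cc(OCc3ccccc3)c3c(=O)cc(-c4ccc(OC)cc4)oc23)c1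
F4 | step 5 | 5,7-bis(benzyloxy)-2-(4-methoxyphenyl)-8-[(trimethylsilyl)ethynyl]chromen-4-one | COc1ccc(-c2cc(=O)c3c(OCc4ccccc4)cc(OCc4ccccc4)c(C#C[Si](C)(C)C)c3o2)cc1
F5 | step 5 | 5,7-bis(benzyloxy)-8-ethynyl-2-(4-methoxyphenyl)chromen-4-one | COc1ccc(-c2cc(=O)c3c(OCc4ccccc4)cc(OCc4ccccc4)c(C#C)c3o2)cc1
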